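**Plan**
- Retrosynthetic cuts, in order: the four aryl O–CH3 bonds; the bond from the catechol ring to ring carbon C6; the C6=C7 unsaturation; the C3–styryl bond together with a 1,3-carbonyl transposition; the bond from the resorcinol ring to C5; the enol-ether C–O bond of a cycloheptane-1,3-dione vinylogous ester.
- Enabling feature: C5 and C6 are the two β-carbons of a latent cycloheptane-1,3-dione (C5 is β to C3, C6 is β to C1). The seven-membered ring is therefore bought, and each aryl group enters by rhodium-catalysed 1,4-addition once the matching enone is unveiled. In the cross-conjugated cyclohepta-2,6-dienone used for the second arylation, C6 is the only β-monosubstituted acceptor carbon.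
- Forward order: dione → vinylogous ester → dienone → arylation at the future C5 → styryllithium addition and acid transposition (carbonyl to C1, styryl on C3) → α'-desaturation → arylation at C6 → demethylation.
- Stereochemistry: C5 is set by catalyst control with [Rh(OH)((R)-binap)]2. C6 is set by addition anti to the C5 aryl group, reinforced by the same ligand (matched pair). The E alkene is carried in from (E)-β-bromostyrene.

Key step: step 6

Remark: locants C1–C7 in the explanations are those of the target ring (C1 carbonyl, C3 styryl, C5 resorcinol ring, C6 catechol ring). The sense of induction of (R)-BINAP on the seven-membered dienones is assumed by analogy with cyclohept-2-enone and has not been checked on these substrates.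

**Step 1**
Reactants: 1 cycloheptane-1,3-dione
Product: 2 3-ethoxycyclohept-2-en-1-one
Conditions: EtOH, p-TsOH·H2O (cat.), toluene, reflux, Dean–Stark
Reagents that add atoms: ethanol, CCO
Why: Acid-catalysed enol etherification of a symmetric 1,3-dione with azeotropic removal of water (vinylogous ester formation); the symmetry of 1 allows only one regioisomer and no stereocentre is formed.

**Step 2**
Reactants: 2 3-ethoxycyclohept-2-en-1-one
Product: 4 3-ethoxycyclohepta-2,6-dien-1-one, via silyl dienol ether 3 (not isolated)
Conditions: LiN(i-Pr)2, Me3SiCl, THF, −78 °C; then Pd(OAc)2 (1.05 equiv), MeCN, 23 °C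
Reagents that add atoms: chlorotrimethylsilane, C[Si](C)(C)Cl (its silyl group is carried by 3 and leaves again on the way to 4)
Why: Kinetic deprotonation of a vinylogous ester takes the α'-hydrogen next to the carbonyl group, the enolate is trapped on oxygen, and Saegusa–Ito oxidation (palladation at the α'-carbon, β-hydride elimination from the only adjacent CH2) installs the second double bond without touching the ethoxy enone; no stereocentre is formed.

**Step 3**
Reactants: 4 3-ethoxycyclohepta-2,6-dien-1-one; 5 3,5-dimethoxyphenylboronic acid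
Product: 6 (R)-6-(3,5-dimethoxyphenyl)-3-ethoxycyclohept-2-en-1-one
Conditions: [Rh(OH)((R)-binap)]2 (1.5 mol %), 5 (2 equiv), dioxane/H2O 10:1, 35 °C
Reagents that add atoms: none
Why: Hayashi–Miyaura rhodium-catalysed asymmetric 1,4-addition: the aryl–rhodium species inserts only the β-monosubstituted enone, because the ethoxy-bearing enone is β,β-disubstituted and deactivated, and (R)-BINAP, which gives (R)-3-arylcycloalkanones from cycloalk-2-enones, should set the new benzylic stereocentre (the future C5) as R.

**Step 4**
Reactants: 6 (R)-6-(3,5-dimethoxyphenyl)-3-ethoxycyclohept-2-en-1-one; 7 (E)-(2-bromoethenyl)benzene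
Product: 9 (R)-5-(3,5-dimethoxyphenyl)-3-[(E)-2-phenylethenyl]cyclohept-2-en-1-one, via carbinol 8 (not isolated)
Conditions: 7, t-BuLi (2 equiv), Et2O, −78 °C; then 6, THF, −78 → 0 °C; then 1 M HCl, 0 → 23 °C
Reagents that add atoms: water, O (the new carbonyl oxygen)
Why: Stork–Danheiser transposition: styryllithium made by bromine–lithium exchange with retention of the E geometry adds 1,2 to the vinylogous ester carbonyl, and aqueous acid ionises the bis-allylic carbinol and hydrolyses the enol ether, which moves the carbonyl group to the former ethoxy carbon (C1) and leaves the styryl group on C3; the stereocentre is remote from every acidic position and is not touched.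

**Step 5**
Reactants: 9 (R)-5-(3,5-dimethoxyphenyl)-3-[(E)-2-phenylethenyl]cyclohept-2-en-1-one
Product: 11 (S)-5-(3,5-dimethoxyphenyl)-3-[(E)-2-phenylethenyl]cyclohepta-2,6-dien-1-one, via silyl dienol ether 10 (not isolated)
Conditions: LiN(i-Pr)2, Me3SiCl, THF, −78 °C; then Pd(OAc)2 (1.05 equiv), MeCN, 23 °C
Reagents that add atoms: chlorotrimethylsilane, C[Si](C)(C)Cl (its silyl group is carried by 10 and leaves again on the way to 11)
Why: Kinetic deprotonation of the enone at −78 °C takes the α'-hydrogen at C7 (cross-conjugated dienolate) in preference to the γ-hydrogen at C4, and Saegusa–Ito oxidation of the silyl dienol ether can eliminate only towards C6, which gives the cross-conjugated 2,6-dienone; C5 is not involved (its descriptor changes only because C6 becomes sp2), and 11 is kept away from base because its C5 hydrogen is now γ to the carbonyl group.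

**Step 6**
Reactants: 11 (S)-5-(3,5-dimethoxyphenyl)-3-[(E)-2-phenylethenyl]cyclohepta-2,6-dien-1-one; 12 3,4-dimethoxyphenylboronic acid
Product: 13 (5S,6S)-6-(3,4-dimethoxyphenyl)-5-(3,5-dimethoxyphenyl)-3-[(E)-2-phenylethenyl]cyclohept-2-en-1-one
Conditions: [Rh(OH)((R)-binap)]2 (2.5 mol %), 12 (2 equiv), dioxane/H2O 10:1, 35 °C, no added base
Reagents that add atoms: none
Why: Transmetalation of 12 to the hydroxorhodium complex gives an aryl species of monovalent rhodium that binds the C6=C7 alkene of 11, inserts it syn (aryl to C6, rhodium to C7 as an oxa-π-allyl enolate) and is released by water, which regenerates Rh–OH; the closest known reaction type is the Hayashi–Miyaura asymmetric 1,4-addition of arylboronic acids to cycloalk-2-enones and 4-substituted cycloalkenones. No ring is closed; the step joins the catechol ring to the finished seven-membered ring. The new stereocentre C6 is controlled twice in the same sense: the C5 aryl group next to the β-carbon blocks its own face so that the new aryl group enters anti (trans-5,6), and (R)-BINAP, which delivers aryl groups in the sense of (R)-3-arylcycloheptanone, should select that same face of the C1/C7/C6 enone (the descriptor is 6S only because C5 outranks C7). Site selectivity among three acceptor positions is needed and comes from substitution: C6 is the only β-monosubstituted enone carbon, C3 is β,β-disubstituted, and the styryl terminus would need a 1,6-addition that rhodium–phosphine catalysts do not favour. The configuration at C5, whose hydrogen is γ to the C1 carbonyl and benzylic, is protected by the base-free hydroxo catalyst at 35 °C, which avoids dienolate formation and migration of the double bond into the conjugated 2,4-dienone. Because the same ligand set C5 in step 3, any minor enantiomer of 11 is a mismatched substrate and should end mainly in the separable cis diastereomer, so 13 should be enantiomerically purer than 11.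

**Step 7**
Reactants: 13 (5S,6S)-6-(3,4-dimethoxyphenyl)-5-(3,5-dimethoxyphenyl)-3-[(E)-2-phenylethenyl]cyclohept-2-en-1-one
Product: 14 (5S,6S)-6-(3,4-dihydroxyphenyl)-5-(3,5-dihydroxyphenyl)-3-[(E)-2-phenylethenyl]cyclohept-2-en-1-one
Conditions: BBr3 (10 equiv), CH2Cl2, −78 → 0 °C; then H2O, 0 °C
Reagents that add atoms: none
Why: Complexation of each aryl methyl ether with BBr3 and SN2 attack of bromide on the methyl group (standard BBr3 demethylation, precedented on chalcone-type enones and stilbenes), followed by hydrolysis of the aryl borates, frees the four phenols; C5 and C6 carry no acidic hydrogen and the E alkene should be retained at low temperature.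

**Compound list**
1 | cycloheptane-1,3-dione | O=C1CC(=O)CCCC1 | starting material
2 | 3-ethoxycyclohept-2-en-1-one | CCOC1=CC(=O)CCCC1 | intermediate
3 | 1-ethoxy-3-(trimethylsilyloxy)cyclohepta-1,3-diene | CCOC1=CC(O[Si](C)(C)C)=CCCC1 | intermediate
4 | 3-ethoxycyclohepta-2,6-dien-1-one | CCOC1=CC(=O)C=CCC1 | intermediate
5 | 3,5-dimethoxyphenylboronic acid | COc1cc(OC)cc(B(O)O)c1 | starting material
6 | (R)-6-(3,5-dimethoxyphenyl)-3-ethoxycyclohept-2-en-1-one | CCOC1=CC(=O)C[C@H](c2cc(OC)cc(OC)c2)CC1 | intermediate
7 | (E)-(2-bromoethenyl)benzene (trans-β-bromostyrene) | Br/C=C/c1ccccc1 | starting material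
8 | (6R)-6-(3,5-dimethoxyphenyl)-3-ethoxy-1-[(E)-2-phenylethenyl]cyclohept-2-en-1-ol, both epimers at the carbinol carbon | CCOC1=CC(O)(/C=C/c2ccccc2)C[C@H](c2cc(OC)cc(OC)c2)CC1 | intermediate
9 | (R)-5-(3,5-dimethoxyphenyl)-3-[(E)-2-phenylethenyl]cyclohept-2-en-1-one | O=C1C=C(/C=C/c2ccccc2)C[C@H](c2cc(OC)cc(OC)c2)CC1 | intermediate
10 | (6R)-6-(3,5-dimethoxyphenyl)-1-[(E)-2-phenylethenyl]-3-(trimethylsilyloxy)cyclohepta-1,3-diene | C[Si](C)(C)OC1=CC[C@@H](c2cc(OC)cc(OC)c2)CC(/C=C/c2ccccc2)=C1 | intermediate
11 | (S)-5-(3,5-dimethoxyphenyl)-3-[(E)-2-phenylethenyl]cyclohepta-2,6-dien-1-one | O=C1C=C(/C=C/c2ccccc2)C[C@H](c2cc(OC)cc(OC)c2)C=C1 | intermediate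
12 | 3,4-dimethoxyphenylboronic acid | COc1ccc(B(O)O)cc1OC | starting material
13 | (5S,6S)-6-(3,4-dimethoxyphenyl)-5-(3,5-dimethoxyphenyl)-3-[(E)-2-phenylethenyl]cyclohept-2-en-1-one (trans) | O=C1C=C(/C=C/c2ccccc2)C[C@H](c2cc(OC)cc(OC)c2)[C@@H](c2ccc(OC)c(OC)c2)C1 | intermediate
14 | (5S,6S)-6-(3,4-dihydroxyphenyl)-5-(3,5-dihydroxyphenyl)-3-[(E)-2-phenylethenyl]cyclohept-2-en-1-one (trans) | O=C1C=C(/C=C/c2ccccc2)C[C@H](c2cc(O)cc(O)c2)[C@@H](c2ccc(O)c(O)c2)C1 | target

Total step count: 7. Longest linear sequence: 7 steps (1 → 14).

**Steps most likely to fail**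

Step 6. The C5 hydrogen of 11 is γ to the carbonyl group and benzylic. Enolisation during a slow addition to the hindered β-carbon can move the C6=C7 double bond into conjugation with the aryl ring and erase the C5 configuration, and facial discrimination on the flexible ring may be incomplete. The fallback sets out from 11 and comes back at 13. It is an aprotic copper-mediated conjugate addition at −78 °C (3,4-(MeO)2C6H3MgBr, CuBr·SMe2, Me3SiCl, THF), governed by the substrate alone (aryl anti to the C5 group). The enolate is trapped as the trimethylsilyl enol ether of 13 F1, and dilute HCl on work-up converts it into 13.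

Step 5. During the palladium stage, re-addition of palladium hydride can shift double bonds or carry the dienone on towards a tropone, and the acetic acid formed in the flask may enolise 11. The fallback sets out from 9 and comes back at 11. The same kinetic enolate (LiN(i-Pr)2, THF, −78 °C) is quenched with PhSeBr to give the 7-(phenylselanyl) derivative of 9 F2, which is isolated. H2O2 and pyridine in CH2Cl2 at 0 °C oxidise it to the corresponding selenoxide F3, whose syn-elimination should give 11 without any transition metal.

Step 7. BBr3 activates the dienone as well as the ethers. Intramolecular Friedel–Crafts attack of the electron-rich rings on C3 or on the styryl terminus, or addition of HBr to the diene, may compete with ether cleavage. The fallback sets out from 4 and comes back at 14. It repeats the route with benzyl ethers, which can be cleaved at −78 °C with BCl3 and pentamethylbenzene as cation scavenger; both benzyl-protected boronic acids are assumed to be purchasable.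
- 3,5-Bis(benzyloxy)phenylboronic acid and 4 under the step 3 conditions give (R)-6-[3,5-bis(benzyloxy)phenyl]-3-ethoxycyclohept-2-en-1-one F4.
- Styryllithium addition as in step 4 gives the carbinol F5 (not isolated), and aqueous acid gives (R)-5-[3,5-bis(benzyloxy)phenyl]-3-[(E)-2-phenylethenyl]cyclohept-2-en-1-one F6.
- Silylation and Pd(OAc)2 as in step 5 give the silyl dienol ether F7 (not isolated) and then (S)-5-[3,5-bis(benzyloxy)phenyl]-3-[(E)-2-phenylethenyl]cyclohepta-2,6-dien-1-one F8.
- 3,4-Bis(benzyloxy)phenylboronic acid under the step 6 conditions gives the tetrabenzyl ether of 14 F9.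
- BCl3, C6HMe5, CH2Cl2, −78 °C then gives 14.

**Further compounds**
F1 | step 6 | trimethylsilyl enol ether of 13 (C1(OSiMe3)=C7, benzylic carbons as in 13) | C[Si](C)(C)OC1=C[C@H](c2ccc(OC)c(OC)c2)[C@@H](c2cc(OC)cc(OC)c2)CC(/C=C/c2ccccc2)=C1
F2 | step 5 | (5S)-5-(3,5-dimethoxyphenyl)-3-[(E)-2-phenylethenyl]-7-(phenylselanyl)cyclohept-2-en-1-one, both C7 epimers | O=C1C=C(/C=C/c2ccccc2)C[C@H](c2cc(OC)cc(OC)c2)CC1[Se]c3ccccc3
F3 | step 5 | selenoxide of F2 | O=C1C=C(/C=C/c2ccccc2)C[C@H](c2cc(OC)cc(OC)c2)CC1[Se](=O)c3ccccc3
F4 | step 7 | (R)-6-[3,5-bis(benzyloxy)phenyl]-3-ethoxycyclohept-2-en-1-one | CCOC1=CC(=O)C[C@H](c2cc(OCc3ccccc3)cc(OCc3ccccc3)c2)CC1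
F5 | step 7 | (6R)-6-[3,5-bis(benzyloxy)phenyl]-3-ethoxy-1-[(E)-2-phenylethenyl]cyclohept-2-en-1-ol, both carbinol epimers | CCOC1=CC(O)(/C=C/c2ccccc2)C[C@H](c2cc(OCc3ccccc3)cc(OCc3ccccc3)c2)CC1
F6 | step 7 | (R)-5-[3,5-bis(benzyloxy)phenyl]-3-[(E)-2-phenylethenyl]cyclohept-2-en-1-one | O=C1C=C(/C=C/c2ccccc2)C[C@H](c2cc(OCc3ccccc3)cc(OCc3ccccc3)c2)CC1
F7 | step 7 | (6R)-6-[3,5-bis(benzyloxy)phenyl]-1-[(E)-2-phenylethenyl]-3-(trimethylsilyloxy)cyclohepta-1,3-diene | C[Si](C)(C)OC1=CC[C@@H](c2cc(OCc3ccccc3)cc(OCc3ccccc3)c2)CC(/C=C/c2ccccc2)=C1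
F8 | step 7 | (S)-5-[3,5-bis(benzyloxy)phenyl]-3-[(E)-2-phenylethenyl]cyclohepta-2,6-dien-1-one | O=C1C=C(/C=C/c2ccccc2)C[C@H](c2cc(OCc3ccccc3)cc(OCc3ccccc3)c2)C=C1
F9 | step 7 | (5S,6S)-6-[3,4-bis(benzyloxy)phenyl]-5-[3,5-bis(benzyloxy)phenyl]-3-[(E)-2-phenylethenyl]cyclohept-2-en-1-one | O=C1C=C(/C=C/c2ccccc2)C[C@H](c2cc(OCc3ccccc3)cc(OCc3ccccc3)c2)[C@@H](c2ccc(OCc3ccccc3)c(OCc3ccccc3)c2)C1
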